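**Retrosynthetic overview**
- Target 21 ⇐ cleavage of two aryl silyl ethers ⇐ O-palmitoylation of benzylic alcohol 18 ⇐ reduction of only the ring A ester of diaryl ether diester 17; the ring B ester is shielded by two ortho substituents.
- Ring A is built onto the ring B oxygen instead of being coupled to it. Its oxygens on C3' (OMe) and C5' (OH) flank C4'–H, the ether oxygen sits on C6' and an ester-level carbon on C1'. This is the pattern left by a 4-aryloxy-1,1-dimethoxy-3-silyloxybuta-1,3-diene (C3'–C6') and a nitroacrylate (C1'–C2'), so the bonds C6'–C1' and C2'–C3' are cut.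
- Diene 10 ⇐ silylation of acylketene acetal 9 ⇐ C-acylation of 1,1-dimethoxyethene by an aryloxyacetyl chloride ⇐ O-alkylation of mono-silylated methyl 2,6-dihydroxy-4-methylbenzoate; dienophile 13 ⇐ methyl acrylate.
- Ring order: ring B is aromatic from the start; ring A is the only ring formed (step 9).

Key step: step 9

Remark: ring A is numbered C1' (carbon carrying the CH2O group), C2' (H), C3' (OMe), C4' (H), C5' (OH), C6' (ether oxygen); 12, 14 and 15 are racemic and none of their stereocentres reaches the target, which has no stereocentre.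

**Step 1**
Reactants: 1 2,6-dihydroxy-4-methylbenzoic acid
Product: 2 methyl 2,6-dihydroxy-4-methylbenzoate
Conditions: MeI (1.2 equiv), KHCO3 (1.2 equiv), DMF, rt
Reagents that add atoms: iodomethane, CI
Why: SN2 O-alkylation of the carboxylate, in which hydrogen carbonate deprotonates only the strongly acidic carboxyl group and leaves the hydrogen-bonded phenols untouched, while the mild conditions avoid the decarboxylation that threatens 2,6-dihydroxybenzoic acids on heating in acid.

**Step 2**
Reactants: 2 methyl 2,6-dihydroxy-4-methylbenzoate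
Product: 3 methyl 2-hydroxy-4-methyl-6-(triisopropylsilyloxy)benzoate
Conditions: iPr3SiCl (1.05 equiv), imidazole, DMF, 0 °C → rt
Reagents that add atoms: chlorotriisopropylsilane, CC(C)[Si](Cl)(C(C)C)C(C)C
Why: Silyl ether formation at one of two equivalent phenols should stop at the mono-ether, because the remaining phenol is locked in a hydrogen bond to the ester carbonyl and reacts far more slowly with the bulky chlorosilane.

**Step 3**
Reactants: 3 methyl 2-hydroxy-4-methyl-6-(triisopropylsilyloxy)benzoate; 4 benzyl bromoacetate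
Product: 5 benzyl 2-[2-(methoxycarbonyl)-5-methyl-3-(triisopropylsilyloxy)phenoxy]acetate
Conditions: K2CO3, acetone, 50 °C
Reagents that add atoms: none
Why: Williamson ether synthesis of the phenoxide with an activated primary bromide, under a base too weak to cleave the aryl triisopropylsilyl ether or to trigger Dieckmann-type closure onto the neighbouring ester.

**Step 4**
Reactants: 5 benzyl 2-[2-(methoxycarbonyl)-5-methyl-3-(triisopropylsilyloxy)phenoxy]acetate
Product: 6 2-[2-(methoxycarbonyl)-5-methyl-3-(triisopropylsilyloxy)phenoxy]acetic acid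
Conditions: H2 (1 atm), 10% Pd/C, EtOAc, rt
Reagents that add atoms: none
Why: Hydrogenolysis of the benzyl ester under neutral conditions, which leaves the methyl ester, the aryl alkyl ether and the aryl silyl ether intact.

**Step 5**
Reactants: 6 2-[2-(methoxycarbonyl)-5-methyl-3-(triisopropylsilyloxy)phenoxy]acetic acid; 7 1,1-dimethoxyethene
Product: 9 methyl 2-(4,4-dimethoxy-2-oxobut-3-enyloxy)-4-methyl-6-(triisopropylsilyloxy)benzoate, via aryloxyacetyl chloride 8 (not isolated)
Conditions: (COCl)2, cat. DMF, CH2Cl2, 0 °C → rt, concentrate; then 7 (2.5 equiv), Et2O, 0 °C → rt, no amine base; product used without chromatography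
Reagents that add atoms: none
Why: Acid chloride formation followed by C-acylation of the nucleophilic ketene acetal (addition to the acyl chloride, then loss of HCl from the chloro acetal) should give the β,β-dimethoxy enone, the second equivalent of 7 taking up HCl as methyl acetate and chloromethane so that no amine is present that could dehydrochlorinate 8 to an aryloxyketene.

**Step 6**
Reactants: 9 methyl 2-(4,4-dimethoxy-2-oxobut-3-enyloxy)-4-methyl-6-(triisopropylsilyloxy)benzoate
Product: 10 methyl 2-[(1Z)-4,4-dimethoxy-2-(trimethylsilyloxy)buta-1,3-dienyloxy]-4-methyl-6-(triisopropylsilyloxy)benzoate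
Conditions: Me3SiOTf (1.2 equiv), Et3N (1.6 equiv), Et2O, 0 °C; filter under argon, use crude
Reagents that add atoms: trimethylsilyl trifluoromethanesulfonate, C[Si](C)(C)OS(=O)(=O)C(F)(F)F
Why: Soft enolisation with O-silylation (silyl enol ether formation) can occur only at the OCH2 group, and the Z enol ether, with the aryloxy group trans to the ketene acetal arm, should predominate because it avoids allylic strain with that arm.

**Step 7**
Reactants: 11 methyl acrylate
Product: 12 methyl 2-iodo-3-nitropropanoate (racemic)
Conditions: N2O4, I2, Et2O, 0 °C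
Reagents that add atoms: dinitrogen tetroxide, [O-][N+](=O)[N+](=O)[O-]; iodine, II
Why: Radical nitro-iodination of the alkene, in which NO2 adds to the unsubstituted terminus and the α-ester radical is trapped by iodine, places nitrogen on C3 and iodine on C2 (the stereocentre is removed in step 8).

**Step 8**
Reactants: 12 methyl 2-iodo-3-nitropropanoate
Product: 13 methyl (E)-3-nitroacrylate
Conditions: NaOAc (anhydrous), Et2O, 0 °C → rt
Reagents that add atoms: none
Why: Acetate-induced dehydroiodination (E1cB through the nitronate) should give the conjugated nitroalkene as the more stable E isomer.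

**Step 9**
Reactants: 10 methyl 2-[(1Z)-4,4-dimethoxy-2-(trimethylsilyloxy)buta-1,3-dienyloxy]-4-methyl-6-(triisopropylsilyloxy)benzoate; 13 methyl (E)-3-nitroacrylate
Product: 16 methyl 3-hydroxy-5-methoxy-2-[2-(methoxycarbonyl)-5-methyl-3-(triisopropylsilyloxy)phenoxy]benzoate, via nitrocyclohexene cycloadduct 14 (not isolated), via cyclohexa-1,4-diene ketal 15 (not isolated)
Conditions: 13 (1.2 equiv), PhMe, 0 °C → rt; then DBU (3 equiv), THF, 0 °C → rt; aqueous work-up
Reagents that add atoms: none
Why: The ketene acetal and the silyloxy group make the diene terminus C6' the nucleophilic end, and in the dienophile the nitro group outweighs the ester, so the ester-bearing carbon C1' (β to nitro) is the electrophilic end; an asynchronous normal-electron-demand Diels–Alder reaction therefore forms C6'–C1' and then C2'–C3', closing ring A as a six-membered carbocycle by [4+2] cycloaddition, the closest known reaction type being the use of β-nitroacrylates as regiochemically reversed propiolate equivalents with alkoxy-silyloxy dienes. The Z enol ether holds the aryloxy group on the outside of the s-cis diene, so the cycloaddition should proceed near room temperature with this very electron-poor dienophile. DBU then removes the C1'–H α to the ester and expels nitrite from C2' (E1cB), nitrite being a much better leaving group than the aryloxide on C6', to give 15. Loss of methanol from the doubly allylic ketal carbon C3' together with the C6' proton aromatises the ring, leaving one methoxy group on C3' and the silyloxy group on C5', and the labile aryl trimethylsilyl ether is hydrolysed on work-up to the C5' phenol. The stereocentres of 14 (ester and nitro trans from the E dienophile) are all erased, so the step needs only regioselectivity, which the matched polarisation of the two partners secures, and chemoselectivity in the elimination, which the leaving-group difference secures; the triisopropylsilyl ether and both methyl esters should be inert to DBU at room temperature.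

**Step 10**
Reactants: 16 methyl 3-hydroxy-5-methoxy-2-[2-(methoxycarbonyl)-5-methyl-3-(triisopropylsilyloxy)phenoxy]benzoate
Product: 17 methyl 3-(tert-butyldimethylsilyloxy)-5-methoxy-2-[2-(methoxycarbonyl)-5-methyl-3-(triisopropylsilyloxy)phenoxy]benzoate
Conditions: tBuMe2SiCl, imidazole, DMF, rt
Reagents that add atoms: tert-butylchlorodimethylsilane, CC(C)(C)[Si](C)(C)Cl
Why: Standard silylation of a phenol that is not hydrogen-bonded to a carbonyl group, which keeps the C5' oxygen from consuming hydride in step 11 and from being acylated in step 12.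

**Step 11**
Reactants: 17 methyl 3-(tert-butyldimethylsilyloxy)-5-methoxy-2-[2-(methoxycarbonyl)-5-methyl-3-(triisopropylsilyloxy)phenoxy]benzoate
Product: 18 methyl 2-[2-(tert-butyldimethylsilyloxy)-6-(hydroxymethyl)-4-methoxyphenoxy]-4-methyl-6-(triisopropylsilyloxy)benzoate
Conditions: (iBu)2AlH (2.2 equiv), CH2Cl2, −78 °C; MeOH, then aq. KNaC4H4O6
Reagents that add atoms: none
Why: Hydride reduction of an ester to the primary alcohol under steric control, since the ring A ester has one ortho substituent whereas the ring B ester is flanked by the aryloxy group and the bulky triisopropylsilyloxy group and should not be attacked at low temperature.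

**Step 12**
Reactants: 18 methyl 2-[2-(tert-butyldimethylsilyloxy)-6-(hydroxymethyl)-4-methoxyphenoxy]-4-methyl-6-(triisopropylsilyloxy)benzoate; 19 palmitoyl chloride
Product: 20 methyl 2-[2-(tert-butyldimethylsilyloxy)-6-(hexadecanoyloxymethyl)-4-methoxyphenoxy]-4-methyl-6-(triisopropylsilyloxy)benzoate
Conditions: Et3N, cat. DMAP, CH2Cl2, 0 °C → rt
Reagents that add atoms: none
Why: Acylation of the only free hydroxyl group with an acid chloride under nucleophilic catalysis, carried out directly after step 11 so that the benzylic alcohol cannot lactonise onto the ring B ester.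

**Step 13**
Reactants: 20 methyl 2-[2-(tert-butyldimethylsilyloxy)-6-(hexadecanoyloxymethyl)-4-methoxyphenoxy]-4-methyl-6-(triisopropylsilyloxy)benzoate
Product: 21 Betaethrin E, methyl 2-[2-(hexadecanoyloxymethyl)-6-hydroxy-4-methoxyphenoxy]-6-hydroxy-4-methylbenzoate
Conditions: Bu4NF (2.5 equiv), AcOH (3 equiv), THF, 0 °C
Reagents that add atoms: none
Why: Fluoride-induced cleavage of both aryl silyl ethers, buffered by acetic acid so that neither ester is hydrolysed or transesterified, and safe for the benzylic palmitate because the C5' phenol is meta to the benzylic carbon and cannot expel the carboxylate through a quinone methide.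

**Compound list**
1 | 2,6-dihydroxy-4-methylbenzoic acid | Cc1cc(O)c(C(=O)O)c(O)c1 | starting material
2 | methyl 2,6-dihydroxy-4-methylbenzoate | COC(=O)c1c(O)cc(C)cc1O | intermediate
3 | methyl 2-hydroxy-4-methyl-6-(triisopropylsilyloxy)benzoate | COC(=O)c1c(O)cc(C)cc1O[Si](C(C)C)(C(C)C)C(C)C | intermediate
4 | benzyl bromoacetate | BrCC(=O)OCc1ccccc1 | starting material
5 | benzyl 2-[2-(methoxycarbonyl)-5-methyl-3-(triisopropylsilyloxy)phenoxy]acetate | COC(=O)c1c(OCC(=O)OCc2ccccc2)cc(C)cc1O[Si](C(C)C)(C(C)C)C(C)C | intermediate
6 | 2-[2-(methoxycarbonyl)-5-methyl-3-(triisopropylsilyloxy)phenoxy]acetic acid | COC(=O)c1c(OCC(=O)O)cc(C)cc1O[Si](C(C)C)(C(C)C)C(C)C | intermediate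
7 | 1,1-dimethoxyethene | C=C(OC)OC | starting material
8 | methyl 2-(2-chloro-2-oxoethoxy)-4-methyl-6-(triisopropylsilyloxy)benzoate (aryloxyacetyl chloride) | COC(=O)c1c(OCC(=O)Cl)cc(C)cc1O[Si](C(C)C)(C(C)C)C(C)C | intermediate (not isolated)
9 | methyl 2-(4,4-dimethoxy-2-oxobut-3-enyloxy)-4-methyl-6-(triisopropylsilyloxy)benzoate | COC(=O)c1c(OCC(=O)C=C(OC)OC)cc(C)cc1O[Si](C(C)C)(C(C)C)C(C)C | intermediate
10 | methyl 2-[(1Z)-4,4-dimethoxy-2-(trimethylsilyloxy)buta-1,3-dienyloxy]-4-methyl-6-(triisopropylsilyloxy)benzoate | COC(OC)=C/C(O[Si](C)(C)C)=C/Oc1cc(C)cc(O[Si](C(C)C)(C(C)C)C(C)C)c1C(=O)OC | intermediate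
11 | methyl acrylate | C=CC(=O)OC | starting material
12 | methyl 2-iodo-3-nitropropanoate (racemic) | COC(=O)C(I)C[N+](=O)[O-] | intermediate
13 | methyl (E)-3-nitroacrylate | COC(=O)/C=C/[N+](=O)[O-] | intermediate
14 | methyl (1,2-trans)-3,3-dimethoxy-6-[2-(methoxycarbonyl)-5-methyl-3-(triisopropylsilyloxy)phenoxy]-2-nitro-5-(trimethylsilyloxy)cyclohex-4-ene-1-carboxylate (racemic, one enantiomer drawn, aryloxy carbon as a mixture of epimers) | COC(=O)[C@@H]1[C@@H]([N+](=O)[O-])C(OC)(OC)C=C(O[Si](C)(C)C)C1Oc1cc(C)cc(O[Si](C(C)C)(C(C)C)C(C)C)c1C(=O)OC | intermediate (not isolated)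
15 | methyl 3,3-dimethoxy-6-[2-(methoxycarbonyl)-5-methyl-3-(triisopropylsilyloxy)phenoxy]-5-(trimethylsilyloxy)cyclohexa-1,4-diene-1-carboxylate (racemic) | COC(=O)C1=CC(OC)(OC)C=C(O[Si](C)(C)C)C1Oc1cc(C)cc(O[Si](C(C)C)(C(C)C)C(C)C)c1C(=O)OC | intermediate (not isolated)
16 | methyl 3-hydroxy-5-methoxy-2-[2-(methoxycarbonyl)-5-methyl-3-(triisopropylsilyloxy)phenoxy]benzoate | COC(=O)c1cc(OC)cc(O)c1Oc1cc(C)cc(O[Si](C(C)C)(C(C)C)C(C)C)c1C(=O)OC | intermediate
17 | methyl 3-(tert-butyldimethylsilyloxy)-5-methoxy-2-[2-(methoxycarbonyl)-5-methyl-3-(triisopropylsilyloxy)phenoxy]benzoate | COC(=O)c1cc(OC)cc(O[Si](C)(C)C(C)(C)C)c1Oc1cc(C)cc(O[Si](C(C)C)(C(C)C)C(C)C)c1C(=O)OC | intermediate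
18 | methyl 2-[2-(tert-butyldimethylsilyloxy)-6-(hydroxymethyl)-4-methoxyphenoxy]-4-methyl-6-(triisopropylsilyloxy)benzoate | OCc1cc(OC)cc(O[Si](C)(C)C(C)(C)C)c1Oc1cc(C)cc(O[Si](C(C)C)(C(C)C)C(C)C)c1C(=O)OC | intermediate
19 | palmitoyl chloride | CCCCCCCCCCCCCCCC(=O)Cl | starting material
20 | methyl 2-[2-(tert-butyldimethylsilyloxy)-6-(hexadecanoyloxymethyl)-4-methoxyphenoxy]-4-methyl-6-(triisopropylsilyloxy)benzoate | CCCCCCCCCCCCCCCC(=O)OCc1cc(OC)cc(O[Si](C)(C)C(C)(C)C)c1Oc1cc(C)cc(O[Si](C(C)C)(C(C)C)C(C)C)c1C(=O)OC | intermediate
21 | Betaethrin E, methyl 2-[2-(hexadecanoyloxymethyl)-6-hydroxy-4-methoxyphenoxy]-6-hydroxy-4-methylbenzoate | CCCCCCCCCCCCCCCC(=O)OCc1cc(OC)cc(O)c1Oc1cc(C)cc(O)c1C(=O)OC | target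

**Step count**
Total: 13 steps. Longest linear sequence: 11 steps (steps 1–6 and 9–13); steps 7 and 8 make the dienophile.

**Steps most likely to fail**

1. Step 9. The cycloaddition may be slow for a diene substituted at both termini, so that the diene hydrolyses or the nitroalkene polymerises first, or it may stop at the open-chain Michael adduct. During aromatisation the aryloxide on C6' may be expelled in place of nitrite. Fallback (sets out from 3, returns at 16): ring A would be taken ready-made and the ether bond formed by copper catalysis. Purchased methyl 2-amino-5-methoxybenzoate (COC(=O)c1cc(OC)ccc1N) is brominated ortho to the amino group (NBS, DMF, 0 °C) to give methyl 2-amino-3-bromo-5-methoxybenzoate F1. Diazotisation and iodide displacement (NaNO2, aq. H2SO4, then KI; Sandmeyer-type iodination) should give methyl 3-bromo-2-iodo-5-methoxybenzoate F2. Ullmann ether synthesis of phenol 3 with F2 at the more reactive, ester-flanked C–I bond (CuI, N,N-dimethylglycine, Cs2CO3, dioxane, 90 °C) should give methyl 3-bromo-5-methoxy-2-[2-(methoxycarbonyl)-5-methyl-3-(triisopropylsilyloxy)phenoxy]benzoate F3. Miyaura borylation (B2pin2, PdCl2(dppf), KOAc, dioxane, 80 °C) then gives the pinacol boronate F4, and oxidation (NaBO3·4H2O, THF–H2O, rt) gives phenol 16.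

2. Step 5. The chloro acetal intermediate may lose chloromethane to give the β-keto ester instead of losing HCl, and the acid-sensitive ketene acetal may hydrolyse on isolation. Fallback (sets out from 3 and 7, returns at 9): the aryl–O–CH2 bond would be formed last. Chloroacetyl chloride (ClCC(=O)Cl), a simple acid chloride that can be used in excess and whose product can be distilled, acylates 7 (2.5 equiv, Et2O, 0 °C → rt) to give 1-chloro-4,4-dimethoxybut-3-en-2-one F5. Williamson alkylation of phenol 3 with F5 (K2CO3, cat. NaI, acetone, rt) should then give 9 directly, bypassing 5, 6 and 8.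

3. Step 11. Discrimination between the two methyl esters may be incomplete, or the new aluminium alkoxide may attack the ring B ester to form an eight-membered lactone. Fallback (sets out from 17, returns at 18): the esters would be told apart by hydrolysis instead of by hydride. Me3SnOH (ClCH2CH2Cl, 70 °C) should cleave only the mono-ortho-substituted ring A methyl ester, since di-ortho-substituted benzoates resist acyl substitution, giving 3-(tert-butyldimethylsilyloxy)-5-methoxy-2-[2-(methoxycarbonyl)-5-methyl-3-(triisopropylsilyloxy)phenoxy]benzoic acid F6. BH3·SMe2 (THF, 0 °C → rt) then reduces the carboxylic acid chemoselectively beside the remaining methyl ester to give 18.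

**Further compounds**
F1 | step 9 | methyl 2-amino-3-bromo-5-methoxybenzoate | COC(=O)c1cc(OC)cc(Br)c1N
F2 | step 9 | methyl 3-bromo-2-iodo-5-methoxybenzoate | COC(=O)c1cc(OC)cc(Br)c1I
F3 | step 9 | methyl 3-bromo-5-methoxy-2-[2-(methoxycarbonyl)-5-methyl-3-(triisopropylsilyloxy)phenoxy]benzoate | COC(=O)c1cc(OC)cc(Br)c1Oc1cc(C)cc(O[Si](C(C)C)(C(C)C)C(C)C)c1C(=O)OC
F4 | step 9 | methyl 5-methoxy-2-[2-(methoxycarbonyl)-5-methyl-3-(triisopropylsilyloxy)phenoxy]-3-(4,4,5,5-tetramethyl-1,3,2-dioxaborolan-2-yl)benzoate | COC(=O)c1cc(OC)cc(B2OC(C)(C)C(C)(C)O2)c1Oc1cc(C)cc(O[Si](C(C)C)(C(C)C)C(C)C)c1C(=O)OC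
F5 | step 5 | 1-chloro-4,4-dimethoxybut-3-en-2-one | COC(OC)=CC(=O)CCl
F6 | step 11 | 3-(tert-butyldimethylsilyloxy)-5-methoxy-2-[2-(methoxycarbonyl)-5-methyl-3-(triisopropylsilyloxy)phenoxy]benzoic acid | OC(=O)c1cc(OC)cc(O[Si](C)(C)C(C)(C)C)c1Oc1cc(C)cc(O[Si](C(C)C)(C(C)C)C(C)C)c1C(=O)OC
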